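**Plan**
- Retrosynthesis: the C4 ketone is traced back to an exocyclic C4=CH2 and the seven phenols to MOM ethers; ring C is then cut at the aryl ether bond O1–C8a, the chain at C2–C3, the biaryl at C5'–C6'' and ring A from its three-carbon unit at C4–C4a.
- Enabling feature: O1–C8a is an aryl–oxygen bond ortho to C4a, the ring A carbon that carries C4. With C4 held as a methylene there is no β-aryloxy ketone to undergo retro-aldol cleavage or elimination to a chalcone, so ring C can close by C–O coupling of the C2 alcohol with a C8a bromide.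
- Forward: three fragments are made separately, a 2-arylallyl pinacolboronate (ring A, from 5-bromoresorcinol), a boronate aldehyde (ring B, from 5-bromovanillin) and a 6-iodoflavone (from apigenin). Ring B and the flavone are joined first, the ring A allyl unit is then added at the aldehyde (C2–C3), ring C is closed, and C4=O is unveiled before global deprotection.
- Stereochemistry: the only stereocentre, C2 (S), is set by a chiral phosphoric acid-catalysed allylboration. The C2–O bond is never broken afterwards and no base is used once the ketone is present.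

Key step: step 16

Remark: apigenin is an inexpensive commercial flavone and is taken as the source of the flavone unit.
Remark: the biaryl axis (three ortho oxygen substituents) is drawn without configuration in the target and is treated as freely rotating; no step addresses it.

**Step 1**
Reactants: 1 5-bromoresorcinol
Product: 2 1-bromo-3,5-bis(methoxymethoxy)benzene
Conditions: MOMCl (2.5 equiv), iPr2NEt, CH2Cl2, 0 °C to rt
Reagents that add atoms: chloromethyl methyl ether, COCCl
Why: Williamson-type O-alkylation of both phenols with the reactive α-chloro ether under amine base is routine and leaves the aryl bromide untouched.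

**Step 2**
Reactants: 2 1-bromo-3,5-bis(methoxymethoxy)benzene
Product: 3 1-bromo-2-iodo-3,5-bis(methoxymethoxy)benzene
Conditions: NIS (1.05 equiv), MeCN, 0 °C to rt, dark
Reagents that add atoms: N-iodosuccinimide, O=C1CCC(=O)N1I
Why: Electrophilic aromatic iodination of the resorcinol diether is expected at C2 (para to one alkoxy group, ortho to the other) and not at the more crowded C4 between the two alkoxy groups, as in related halogenations and formylations of 5-bromoresorcinol diethers.

**Step 3**
Reactants: 3 1-bromo-2-iodo-3,5-bis(methoxymethoxy)benzene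
Product: 5 ethyl 2-[2-bromo-4,6-bis(methoxymethoxy)phenyl]-2-oxoacetate, via arylmagnesium chloride 4 (not isolated)
Conditions: iPrMgCl·LiCl (1.05 equiv), THF, −40 °C; cannulate into diethyl oxalate (3 equiv), THF, −78 to −30 °C; aq NH4Cl
Reagents that add atoms: diethyl oxalate, CCOC(=O)C(=O)OCC (isopropylmagnesium chloride, CC(C)[Mg]Cl, supplies MgCl to intermediate 4 only)
Why: Iodine–magnesium exchange is far faster at C–I than at C–Br and the ortho-bromoaryl Grignard reagent resists aryne formation at low temperature, so acylation with excess oxalate (inverse addition) should stop at the aryl keto ester.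

**Step 4**
Reactants: 5 ethyl 2-[2-bromo-4,6-bis(methoxymethoxy)phenyl]-2-oxoacetate
Product: 6 ethyl 2-[2-bromo-4,6-bis(methoxymethoxy)phenyl]prop-2-enoate
Conditions: Ph3PCH3Br (1.3 equiv), KN(SiMe3)2 (1.2 equiv), THF, 0 °C; then 5, −78 °C to rt
Reagents that add atoms: methyltriphenylphosphonium bromide, C[P+](c1ccccc1)(c1ccccc1)c1ccccc1.[Br-]
Why: Wittig methylenation, in which the strongly electrophilic ketone carbonyl of the α-keto ester reacts with the unstabilised ylide in preference to the ester, as in standard preparations of 2-arylacrylates.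

**Step 5**
Reactants: 6 ethyl 2-[2-bromo-4,6-bis(methoxymethoxy)phenyl]prop-2-enoate
Product: 7 2-[2-bromo-4,6-bis(methoxymethoxy)phenyl]prop-2-en-1-ol
Conditions: iBu2AlH (2.5 equiv), CH2Cl2, −78 to 0 °C; aq potassium sodium tartrate
Reagents that add atoms: none
Why: 1,2-Reduction of an α,β-unsaturated ester by iBu2AlH gives the allylic alcohol and tolerates the aryl bromide and the acetals.

**Step 6**
Reactants: 7 2-[2-bromo-4,6-bis(methoxymethoxy)phenyl]prop-2-en-1-ol
Product: 8 2-[2-bromo-4,6-bis(methoxymethoxy)phenyl]prop-2-en-1-yl methyl carbonate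
Conditions: ClCO2Me, pyridine, CH2Cl2, 0 °C
Reagents that add atoms: methyl chloroformate, COC(=O)Cl
Why: Acylation of a primary allylic alcohol with a chloroformate under pyridine is routine and installs the leaving group for the borylation.

**Step 7**
Reactants: 8 2-[2-bromo-4,6-bis(methoxymethoxy)phenyl]prop-2-en-1-yl methyl carbonate
Product: 9 2-{2-[2-bromo-4,6-bis(methoxymethoxy)phenyl]prop-2-en-1-yl}-4,4,5,5-tetramethyl-1,3,2-dioxaborolane
Conditions: B2pin2 (1.5 equiv), CuCl (5 mol %), Xantphos (5 mol %), KOtBu (10 mol %), THF, rt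
Reagents that add atoms: bis(pinacolato)diboron, CC1(C)OB(OC1(C)C)B1OC(C)(C)C(C)(C)O1
Why: Copper-catalysed allylic borylation (borylcupration of the alkene, then β-alkoxide elimination) converts allylic carbonates into allyl pinacolboronates at room temperature, where an aryl bromide is inert; the allyl unit is symmetric about its central carbon, so regiochemistry is not an issue.

**Step 8**
Reactants: 10 5-bromovanillin
Product: 11 3-bromo-4,5-dihydroxybenzaldehyde
Conditions: AlCl3 (1.1 equiv), pyridine (4.4 equiv), CH2Cl2, reflux; aq HCl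
Reagents that add atoms: none
Why: Chelation-assisted Lewis-acid ether cleavage, in which aluminium bound between the phenoxide and the neighbouring methoxy oxygen activates only that methyl group for loss as chloromethane, the classic selective demethylation of 5-halovanillins.

**Step 9**
Reactants: 11 3-bromo-4,5-dihydroxybenzaldehyde
Product: 12 3-bromo-4,5-bis(methoxymethoxy)benzaldehyde
Conditions: MOMCl (2.5 equiv), iPr2NEt, CH2Cl2, 0 °C to rt
Reagents that add atoms: chloromethyl methyl ether, COCCl
Why: O-Alkylation of both catechol hydroxyls with the α-chloro ether under amine base is routine and does not affect the aldehyde.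

**Step 10**
Reactants: 12 3-bromo-4,5-bis(methoxymethoxy)benzaldehyde
Product: 13 3,4-bis(methoxymethoxy)-5-(4,4,5,5-tetramethyl-1,3,2-dioxaborolan-2-yl)benzaldehyde
Conditions: B2pin2, PdCl2(dppf) (3 mol %; [1,1'-bis(diphenylphosphino)ferrocene]palladium dichloride), KOAc, 1,4-dioxane, 85 °C
Reagents that add atoms: bis(pinacolato)diboron, CC1(C)OB(OC1(C)C)B1OC(C)(C)C(C)(C)O1
Why: Miyaura borylation of an aryl bromide with acetate as a weak base tolerates aldehydes and acetals and places boron on the less hindered coupling partner.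

**Step 11**
Reactants: 14 apigenin
Product: 15 5-hydroxy-7-(methoxymethoxy)-2-[4-(methoxymethoxy)phenyl]-4H-chromen-4-one
Conditions: MOMCl (2.2 equiv), K2CO3, acetone, rt
Reagents that add atoms: chloromethyl methyl ether, COCCl
Why: Selective O-alkylation, since the 7-OH and 4'-OH are acidic and unhindered whereas the 5-OH is locked in a hydrogen bond to the C4 carbonyl and stays free under mild carbonate conditions.

**Step 12**
Reactants: 15 5-hydroxy-7-(methoxymethoxy)-2-[4-(methoxymethoxy)phenyl]-4H-chromen-4-one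
Product: 16 5-hydroxy-6-iodo-7-(methoxymethoxy)-2-[4-(methoxymethoxy)phenyl]-4H-chromen-4-one
Conditions: BnMe3N·ICl2 (1.1 equiv), CaCO3, CH2Cl2/MeOH, rt
Reagents that add atoms: benzyltrimethylammonium dichloroiodate, C[N+](C)(C)Cc1ccccc1.Cl[I-]Cl
Why: Electrophilic aromatic iodination of 5,7-dioxygenated flavones with a free 5-OH and an alkylated 7-oxygen is known to go to C6 (ortho to the free phenol) and not to C8, and CaCO3 scavenges HCl so the acetals should survive.

**Step 13**
Reactants: 16 5-hydroxy-6-iodo-7-(methoxymethoxy)-2-[4-(methoxymethoxy)phenyl]-4H-chromen-4-one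
Product: 17 6-iodo-5,7-bis(methoxymethoxy)-2-[4-(methoxymethoxy)phenyl]-4H-chromen-4-one
Conditions: NaH (1.5 equiv), MOMCl (1.5 equiv), DMF, 0 °C to rt
Reagents that add atoms: chloromethyl methyl ether, COCCl
Why: Irreversible deprotonation breaks the 5-OH/C4=O chelate and the small, reactive α-chloro ether alkylates the hindered phenoxide, removing a phenol that could bind palladium in later steps.

**Step 14**
Reactants: 17 6-iodo-5,7-bis(methoxymethoxy)-2-[4-(methoxymethoxy)phenyl]-4H-chromen-4-one; 13 3,4-bis(methoxymethoxy)-5-(4,4,5,5-tetramethyl-1,3,2-dioxaborolan-2-yl)benzaldehyde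
Product: 18 3-{5,7-bis(methoxymethoxy)-2-[4-(methoxymethoxy)phenyl]-4-oxo-4H-chromen-6-yl}-4,5-bis(methoxymethoxy)benzaldehyde
Conditions: Pd(OAc)2 (5 mol %), SPhos (10 mol %), K3PO4 (3 equiv), toluene/H2O (10:1), 90 °C
Reagents that add atoms: none
Why: Suzuki–Miyaura coupling with a dialkyl(biaryl)phosphine ligand is the standard way to make tri-ortho-substituted biaryls; the hindered partner is the iodide (fast oxidative addition) and the boronate is the less hindered one, and aldehyde, flavone and acetals are compatible.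

**Step 15**
Reactants: 18 3-{5,7-bis(methoxymethoxy)-2-[4-(methoxymethoxy)phenyl]-4-oxo-4H-chromen-6-yl}-4,5-bis(methoxymethoxy)benzaldehyde; 9 2-{2-[2-bromo-4,6-bis(methoxymethoxy)phenyl]prop-2-en-1-yl}-4,4,5,5-tetramethyl-1,3,2-dioxaborolane
Product: 20 6-{5-[(1S)-3-[2-bromo-4,6-bis(methoxymethoxy)phenyl]-1-hydroxybut-3-en-1-yl]-2,3-bis(methoxymethoxy)phenyl}-5,7-bis(methoxymethoxy)-2-[4-(methoxymethoxy)phenyl]-4H-chromen-4-one, via pinacol borate ester 19 (not isolated)
Conditions: 9 (1.3 equiv), (S)-TRIP (10 mol %), 4 Å MS, toluene, −30 to 0 °C; then aq NaHCO3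
Reagents that add atoms: none
Why: Chiral phosphoric acid-catalysed allylboration of an aryl aldehyde through a closed chair six-membered transition state, in which (S)-TRIP [(S)-3,3'-bis(2,4,6-triisopropylphenyl)-1,1'-binaphthyl-2,2'-diyl hydrogen phosphate] activates the boronate oxygen and is expected to direct the allyl terminus to the si face of the formyl group (assigned by analogy with the known pairing of the (R)-acid with re-face attack on aryl aldehydes, to be confirmed on the first batch), giving the (S)-carbinol with transposition of the allyl unit to the 1,1-disubstituted alkene.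

**Step 16**
Reactants: 20 the (S)-bromo homoallylic alcohol
Product: 21 6-{5-[(2S)-5,7-bis(methoxymethoxy)-4-methylidene-3,4-dihydro-2H-chromen-2-yl]-2,3-bis(methoxymethoxy)phenyl}-5,7-bis(methoxymethoxy)-2-[4-(methoxymethoxy)phenyl]-4H-chromen-4-one
Conditions: Pd(OAc)2 (5 mol %), 2-(di-tert-butylphosphino)-1,1'-binaphthyl (7.5 mol %), Cs2CO3 (1.5 equiv), toluene (degassed), 70 °C
Reagents that add atoms: none
Why: Zerovalent palladium, formed in the flask from Pd(OAc)2 and the phosphine, inserts into the C8a–Br bond of ring A; carbonate-assisted exchange of bromide for the C2 alkoxide gives a seven-membered aryl(alkoxo) palladacycle of divalent palladium (Pd, C8a, C4a, C4, C3, C2, O1), and C–O reductive elimination releases the product and returns zerovalent palladium. The closest known reaction type is the palladium-catalysed intramolecular etherification of ortho-(hydroxyalkyl)aryl bromides by primary and secondary alcohols to chromans under di-tert-butyl(biaryl)phosphine ligation. Ring C closes as a six-membered ring by O1–C8a bond formation, the oxygen being tethered through C2–C3–C4 to the ortho carbon C4a, and not by substitution at C2. No stereocentre is created, and because the C2–O bond stays intact the (S) configuration from step 15 is carried over. The step needs reductive elimination to outrun β-hydride elimination of the benzylic palladium alkoxide, which the bulky electron-rich ligand and the rigid 1,1-disubstituted alkene holding O1 near C8a should secure. The single C–Br bond fixes the site, the C4 methylene leaves no ketone for carbonate-induced retro-aldol cleavage or chalcone formation, and Heck insertion of the ortho alkene is geometrically impossible (it would need a three- or four-membered ring).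

**Step 17**
Reactants: 21 the (2S)-4-methyleneflavan
Product: 23 6-{5-[(2S)-5,7-bis(methoxymethoxy)-4-oxo-3,4-dihydro-2H-chromen-2-yl]-2,3-bis(methoxymethoxy)phenyl}-5,7-bis(methoxymethoxy)-2-[4-(methoxymethoxy)phenyl]-4H-chromen-4-one, via 4-hydroxy-4-(hydroxymethyl)flavan diol 22 (not isolated)
Conditions: OsO4 (3 mol %), NaIO4 (4 equiv), 2,6-lutidine (2 equiv), 1,4-dioxane/H2O (3:1), rt
Reagents that add atoms: osmium tetroxide, O=[Os](=O)(=O)=O (delivers the C4 oxygen; regenerated by sodium periodate, [Na+].[O-]I(=O)(=O)=O)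
Why: Lemieux–Johnson oxidative cleavage, in which the electron-rich exocyclic styrene is dihydroxylated much faster than the electron-poor C2=C3 bond of the flavone and periodate cleaves the diol to the aryl ketone under buffered, near-neutral conditions that should not epimerise C2.

**Step 18**
Reactants: 23 the heptakis(methoxymethyl) flavanone
Product: 24 (2S)-2-{3,4-dihydroxy-5-[5,7-dihydroxy-2-(4-hydroxyphenyl)-4-oxo-4H-chromen-6-yl]phenyl}-5,7-dihydroxy-2,3-dihydro-4H-chromen-4-one (CNP0176432.1)
Conditions: 3 M HCl, MeOH/THF, 45 °C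
Reagents that add atoms: none
Why: Acid-catalysed acetal exchange removes all seven methoxymethyl ethers as dimethoxymethane, a standard final step for flavanones in which the C2–O1 bond and the C2 configuration are expected to survive mild acid.

**Compound list**
1 | 5-bromoresorcinol | Oc1cc(O)cc(Br)c1 | starting material
2 | 1-bromo-3,5-bis(methoxymethoxy)benzene | COCOc1cc(OCOC)cc(Br)c1 | intermediate
3 | 1-bromo-2-iodo-3,5-bis(methoxymethoxy)benzene | COCOc1cc(OCOC)c(I)c(Br)c1 | intermediate
4 | [2-bromo-4,6-bis(methoxymethoxy)phenyl]magnesium chloride (not isolated) | COCOc1cc(OCOC)c([Mg]Cl)c(Br)c1 | intermediate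
5 | ethyl 2-[2-bromo-4,6-bis(methoxymethoxy)phenyl]-2-oxoacetate | CCOC(=O)C(=O)c1c(Br)cc(OCOC)cc1OCOC | intermediate
6 | ethyl 2-[2-bromo-4,6-bis(methoxymethoxy)phenyl]prop-2-enoate | CCOC(=O)C(=C)c1c(Br)cc(OCOC)cc1OCOC | intermediate
7 | 2-[2-bromo-4,6-bis(methoxymethoxy)phenyl]prop-2-en-1-ol | C=C(CO)c1c(Br)cc(OCOC)cc1OCOC | intermediate
8 | 2-[2-bromo-4,6-bis(methoxymethoxy)phenyl]prop-2-en-1-yl methyl carbonate | C=C(COC(=O)OC)c1c(Br)cc(OCOC)cc1OCOC | intermediate
9 | 2-{2-[2-bromo-4,6-bis(methoxymethoxy)phenyl]prop-2-en-1-yl}-4,4,5,5-tetramethyl-1,3,2-dioxaborolane | C=C(CB1OC(C)(C)C(C)(C)O1)c1c(Br)cc(OCOC)cc1OCOC | intermediate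
10 | 5-bromovanillin | COc1cc(C=O)cc(Br)c1O | starting material
11 | 3-bromo-4,5-dihydroxybenzaldehyde | O=Cc1cc(O)c(O)c(Br)c1 | intermediate
12 | 3-bromo-4,5-bis(methoxymethoxy)benzaldehyde | O=Cc1cc(OCOC)c(OCOC)c(Br)c1 | intermediate
13 | 3,4-bis(methoxymethoxy)-5-(4,4,5,5-tetramethyl-1,3,2-dioxaborolan-2-yl)benzaldehyde | O=Cc1cc(OCOC)c(OCOC)c(B2OC(C)(C)C(C)(C)O2)c1 | intermediate
14 | apigenin, 5,7-dihydroxy-2-(4-hydroxyphenyl)-4H-chromen-4-one | O=c1cc(-c2ccc(O)cc2)oc2cc(O)cc(O)c12 | starting material
15 | 5-hydroxy-7-(methoxymethoxy)-2-[4-(methoxymethoxy)phenyl]-4H-chromen-4-one | COCOc1ccc(-c2cc(=O)c3c(O)cc(OCOC)cc3o2)cc1 | intermediate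
16 | 5-hydroxy-6-iodo-7-(methoxymethoxy)-2-[4-(methoxymethoxy)phenyl]-4H-chromen-4-one | COCOc1ccc(-c2cc(=O)c3c(O)c(I)c(OCOC)cc3o2)cc1 | intermediate
17 | 6-iodo-5,7-bis(methoxymethoxy)-2-[4-(methoxymethoxy)phenyl]-4H-chromen-4-one | COCOc1ccc(-c2cc(=O)c3c(OCOC)c(I)c(OCOC)cc3o2)cc1 | intermediate
18 | 3-{5,7-bis(methoxymethoxy)-2-[4-(methoxymethoxy)phenyl]-4-oxo-4H-chromen-6-yl}-4,5-bis(methoxymethoxy)benzaldehyde | O=Cc1cc(OCOC)c(OCOC)c(-c2c(OCOC)cc3oc(-c4ccc(OCOC)cc4)cc(=O)c3c2OCOC)c1 | intermediate
19 | (S)-O-pinacolboryl ether of alcohol 20 (not isolated) | C=C(C[C@@H](c1cc(OCOC)c(OCOC)c(-c2c(OCOC)cc3oc(-c4ccc(OCOC)cc4)cc(=O)c3c2OCOC)c1)OB1OC(C)(C)C(C)(C)O1)c1c(Br)cc(OCOC)cc1OCOC | intermediate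
20 | (S)-bromo homoallylic alcohol, 6-{5-[(1S)-3-[2-bromo-4,6-bis(methoxymethoxy)phenyl]-1-hydroxybut-3-en-1-yl]-2,3-bis(methoxymethoxy)phenyl}-5,7-bis(methoxymethoxy)-2-[4-(methoxymethoxy)phenyl]-4H-chromen-4-one | C=C(C[C@@H](c1cc(OCOC)c(OCOC)c(-c2c(OCOC)cc3oc(-c4ccc(OCOC)cc4)cc(=O)c3c2OCOC)c1)O)c1c(Br)cc(OCOC)cc1OCOC | intermediate
21 | (2S)-4-methyleneflavan, 6-{5-[(2S)-5,7-bis(methoxymethoxy)-4-methylidene-3,4-dihydro-2H-chromen-2-yl]-2,3-bis(methoxymethoxy)phenyl}-5,7-bis(methoxymethoxy)-2-[4-(methoxymethoxy)phenyl]-4H-chromen-4-one | C=C1C[C@@H](c2cc(OCOC)c(OCOC)c(-c3c(OCOC)cc4oc(-c5ccc(OCOC)cc5)cc(=O)c4c3OCOC)c2)Oc2cc(OCOC)cc(OCOC)c21 | intermediate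
22 | (2S)-4-hydroxy-4-(hydroxymethyl)flavan diol, both C4 epimers (not isolated) | OCC1(O)C[C@@H](c2cc(OCOC)c(OCOC)c(-c3c(OCOC)cc4oc(-c5ccc(OCOC)cc5)cc(=O)c4c3OCOC)c2)Oc2cc(OCOC)cc(OCOC)c21 | intermediate
23 | (2S)-heptakis(methoxymethyl) flavanone, 6-{5-[(2S)-5,7-bis(methoxymethoxy)-4-oxo-3,4-dihydro-2H-chromen-2-yl]-2,3-bis(methoxymethoxy)phenyl}-5,7-bis(methoxymethoxy)-2-[4-(methoxymethoxy)phenyl]-4H-chromen-4-one | O=C1C[C@@H](c2cc(OCOC)c(OCOC)c(-c3c(OCOC)cc4oc(-c5ccc(OCOC)cc5)cc(=O)c4c3OCOC)c2)Oc2cc(OCOC)cc(OCOC)c21 | intermediate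
24 | CNP0176432.1, (2S)-2-{3,4-dihydroxy-5-[5,7-dihydroxy-2-(4-hydroxyphenyl)-4-oxo-4H-chromen-6-yl]phenyl}-5,7-dihydroxy-2,3-dihydro-4H-chromen-4-one | O=C1C[C@@H](c2cc(O)c(O)c(-c3c(O)cc4oc(-c5ccc(O)cc5)cc(=O)c4c3O)c2)Oc2cc(O)cc(O)c21 | target

**Total step count:** 18
**Longest linear sequence:** 11 steps (steps 1–7, then 15–18, from 5-bromoresorcinol)

**Steps most likely to fail**

Step 16. β-Hydride elimination of the benzylic palladium alkoxide may outrun C–O reductive elimination, oxidising the carbinol to a ketone with loss of bromine, and the resulting palladium hydride may move the exocyclic double bond into ring C. The fallback closes ring C through the O1–C2 bond with inversion instead. It sets out from aldehyde 18 and boronate 9, which are combined as in step 15 but with (R)-TRIP, to give through the (R)-pinacol borate ester F1 the (R)-bromo homoallylic alcohol F2. Miyaura borylation of the C8a–Br bond (B2pin2, PdCl2(dppf), KOAc, dioxane, 85 °C) should give the (R)-aryl pinacolboronate F3. Oxidation with NaBO3 in THF/water should give the (R)-phenol alcohol F4. Mitsunobu cyclisation (PPh3, diisopropyl azodicarboxylate, THF, 0 °C) then displaces the activated C2 oxygen by the phenol with inversion and rejoins the route at 21.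

Step 15. Facial selectivity may be poor because the bulky 2-aryl group disturbs the ordered transition state, the basic flavone carbonyl can sequester the acid, and an uncatalysed background reaction can compete. The fallback is a chromium-catalysed asymmetric Nozaki–Hiyama–Kishi allylation. It sets out from allylic alcohol 7, which an Appel reaction (CBr4, PPh3, CH2Cl2, 0 °C) converts into 2-[2-bromo-4,6-bis(methoxymethoxy)phenyl]allyl bromide F5. Addition of F5 to aldehyde 18 with CrCl2 (10 mol %), Mn powder, Me3SiCl and a chiral bis(oxazolinyl)carbazole ligand in THF (ligand enantiomer chosen for the (S)-carbinol) should give the (S)-trimethylsilyl ether F6; the aryl bromide is inert to divalent chromium in the absence of nickel. Desilylation with Bu4NF rejoins the route at 20.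

Step 14. Transmetalation at the tri-ortho-substituted coupling site may be slow, so that base-mediated protodeboronation of 13 and hydrodeiodination of 17 win. The fallback is a base-free Stille coupling. It sets out from bromide 12, which is stannylated (Bu3SnSnBu3, Pd(PPh3)4, toluene, 100 °C) to 3,4-bis(methoxymethoxy)-5-(tributylstannyl)benzaldehyde F7. Coupling of F7 with iodide 17 (Pd(PPh3)4, CuI, CsF, DMF, 45 °C) rejoins the route at 18.

**Further compounds**
F1 | step 16 | (R)-O-pinacolboryl ether of F2 (not isolated) | C=C(C[C@H](c1cc(OCOC)c(OCOC)c(-c2c(OCOC)cc3oc(-c4ccc(OCOC)cc4)cc(=O)c3c2OCOC)c1)OB1OC(C)(C)C(C)(C)O1)c1c(Br)cc(OCOC)cc1OCOC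
F2 | step 16 | (R)-bromo homoallylic alcohol (enantiomer of 20) | C=C(C[C@H](c1cc(OCOC)c(OCOC)c(-c2c(OCOC)cc3oc(-c4ccc(OCOC)cc4)cc(=O)c3c2OCOC)c1)O)c1c(Br)cc(OCOC)cc1OCOC
F3 | step 16 | (R)-homoallylic alcohol with a pinacolboryl group at C8a in place of bromine | C=C(C[C@H](c1cc(OCOC)c(OCOC)c(-c2c(OCOC)cc3oc(-c4ccc(OCOC)cc4)cc(=O)c3c2OCOC)c1)O)c1c(B2OC(C)(C)C(C)(C)O2)cc(OCOC)cc1OCOC
F4 | step 16 | (R)-homoallylic alcohol with a free phenol at C8a | C=C(C[C@H](c1cc(OCOC)c(OCOC)c(-c2c(OCOC)cc3oc(-c4ccc(OCOC)cc4)cc(=O)c3c2OCOC)c1)O)c1c(O)cc(OCOC)cc1OCOC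
F5 | step 15 | 1-bromo-2-(3-bromoprop-1-en-2-yl)-3,5-bis(methoxymethoxy)benzene | C=C(CBr)c1c(Br)cc(OCOC)cc1OCOC
F6 | step 15 | (S)-trimethylsilyl ether of 20 | C=C(C[C@@H](c1cc(OCOC)c(OCOC)c(-c2c(OCOC)cc3oc(-c4ccc(OCOC)cc4)cc(=O)c3c2OCOC)c1)O[Si](C)(C)C)c1c(Br)cc(OCOC)cc1OCOC
F7 | step 14 | 3,4-bis(methoxymethoxy)-5-(tributylstannyl)benzaldehyde | O=Cc1cc(OCOC)c(OCOC)c([Sn](CCCC)(CCCC)CCCC)c1
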